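**Retrosynthetic overview**
- Target ⇒ C-4(flavan)–C-5(flavonol) bond: acid-mediated Friedel–Crafts capture of a flavan-4-yl quinone methide (from the 2,3-trans-flavan-3,4-diol) by melanoxetin; this sets C-4 (3,4-trans).
- Diol and melanoxetin ⇒ the two enantiomers of one racemic trans-dihydroflavonol, the biosynthetic branch point: the (2R,3R) half is kept and reduced, the (2S,3S) half is oxidised to the achiral flavonol.
- The enantiomers are parted by a transfer-hydrogenative kinetic resolution, so neither is discarded.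
- Racemic dihydroflavonol ⇒ 2'-hydroxychalcone by one oxidative cyclisation (oxa-Michael closure plus C-3 hydroxylation); this is the only ring-forming step and builds ring C of both halves at once.
- Chalcone ⇒ gallacetophenone + 3,4-bis(benzyloxy)benzaldehyde (rings A and B are bought).

Reading of the target: an all-trans (2R,3S,4R)-3',4',7,8-tetrahydroxyflavan-3-ol unit joined from C-4 to C-5 of 3,7,8,3',4'-pentahydroxyflavone (melanoxetin).

Step 1
Reactants: 1 1-(2,3,4-trihydroxyphenyl)ethan-1-one (gallacetophenone)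
Product: 2 1-[3,4-bis(benzyloxy)-2-hydroxyphenyl]ethan-1-one
Conditions: BnBr (2.1 equiv), K2CO3 (2.2 equiv), acetone, reflux, 6 h
Reagents that add atoms: benzyl bromide, BrCc1ccccc1
Why: Williamson etherification in which the 2-OH, hydrogen-bonded to the acetyl carbonyl, is the least reactive phenol, so two equivalents alkylate only O-4 and O-3 and leave the phenol needed for ring closure.

Step 2
Reactants: 2 1-[3,4-bis(benzyloxy)-2-hydroxyphenyl]ethan-1-one; 3 3,4-bis(benzyloxy)benzaldehyde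
Product: 4 (E)-1-[3,4-bis(benzyloxy)-2-hydroxyphenyl]-3-[3,4-bis(benzyloxy)phenyl]prop-2-en-1-one
Conditions: KOH (50% aq., 5 equiv), EtOH–THF, 25 °C, 24 h; then dil. HCl
Reagents that add atoms: none
Why: Claisen–Schmidt aldol condensation whose E1cB dehydration gives only the (E)-enone, with benzyl ethers and the 2'-phenoxide stable to hydroxide.

Step 3
Reactants: 4 (E)-1-[3,4-bis(benzyloxy)-2-hydroxyphenyl]-3-[3,4-bis(benzyloxy)phenyl]prop-2-en-1-one
Product: 6 racemic (2R*,3R*)-7,8-bis(benzyloxy)-2-[3,4-bis(benzyloxy)phenyl]-3-hydroxychroman-4-one, via flavanone enolate 5 (not isolated)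
Conditions: 30% H2O2 (3 equiv), 2 M NaOH (2.5 equiv), MeOH–THF, 0 °C, 2–3 h; quench AcOH/Na2SO3
Reagents that add atoms: hydrogen peroxide, OO
Why: Algar–Flynn–Oyamada oxidative cyclisation stopped at the dihydroflavonol stage, in which the 2'-phenoxide closes ring C by 6-endo oxa-Michael addition (the chalcone isomerase event) and the enolate is hydroxylated at C-3 by H2O2 anti to the equatorial 2-aryl group (the flavanone 3-hydroxylase event), giving the 2,3-trans racemate; the over-oxidised flavonol by-product is the compound made in step 5 and is pooled with it.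

Step 4
Reactants: 6 racemic (2R*,3R*)-7,8-bis(benzyloxy)-2-[3,4-bis(benzyloxy)phenyl]-3-hydroxychroman-4-one
Product: 7 (2R,3R)-7,8-bis(benzyloxy)-2-[3,4-bis(benzyloxy)phenyl]-3-hydroxychroman-4-one (unreacted enantiomer) and 8 (2S,3R,4S)-7,8-bis(benzyloxy)-2-[3,4-bis(benzyloxy)phenyl]chromane-3,4-diol (reduced enantiomer); separated on silica
Conditions: RuCl(p-cymene)[(R,R)-TsDPEN] (1 mol%), HCO2H–Et3N (5:2), EtOAc, 25 °C, stopped at 52–55% conversion (chiral HPLC)
Reagents that add atoms: none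
Why: Proposed new method: Noyori–Ikariya asymmetric transfer hydrogenation run as a kinetic resolution, in which the (R,R)-catalyst delivers hydride to the same carbonyl face of both enantiomers (the face that gives (R)-chroman-4-ol from chroman-4-one), which for the (2S,3S)-ketone is the favoured axial trajectory to the all-trans diol 8 (matched, fast) and for the (2R,3R)-ketone the disfavoured approach to a 3,4-cis diol (mismatched, slow), so 7 is recovered in high ee once conversion passes 50%; the closest known reactions are the transfer-hydrogenative kinetic resolution of racemic flavanones and the reduction of chroman-4-ones with the same catalysts.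

Step 5
Reactants: 8 (2S,3R,4S)-7,8-bis(benzyloxy)-2-[3,4-bis(benzyloxy)phenyl]chromane-3,4-diol
Product: 11 7,8-bis(benzyloxy)-2-[3,4-bis(benzyloxy)phenyl]-3-hydroxy-4H-chromen-4-one (tetra-O-benzylmelanoxetin), via (2S,3S)-dihydroflavonol 9 (not isolated), via (2S)-flavan-3,4-dione 10 (not isolated)
Conditions: IBX (3 equiv), DMSO, 40 °C, 12 h
Reagents that add atoms: none
Why: IBX oxidation of a 1,2-diol to the 1,2-dione without C–C cleavage (benzylic carbinol first, then the α-ketol), after which the 3,4-dione enolises irreversibly to the aromatic 3-hydroxychromone and both stereocentres of the unwanted enantiomer are erased.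

Step 6
Reactants: 11 7,8-bis(benzyloxy)-2-[3,4-bis(benzyloxy)phenyl]-3-hydroxy-4H-chromen-4-one
Product: 12 2-(3,4-dihydroxyphenyl)-3,7,8-trihydroxy-4H-chromen-4-one (melanoxetin)
Conditions: H2 (1 atm), 10% Pd/C, THF–MeOH (1:1), 25 °C, 4 h; filtered under Ar
Reagents that add atoms: none
Why: Hydrogenolysis of the four benzyl aryl ethers, under which the chromone C2=C3 bond and carbonyl are not reduced.

Step 7
Reactants: 7 (2R,3R)-7,8-bis(benzyloxy)-2-[3,4-bis(benzyloxy)phenyl]-3-hydroxychroman-4-one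
Product: 13 (2R,3R)-2-(3,4-dihydroxyphenyl)-3,7,8-trihydroxychroman-4-one
Conditions: H2 (1 atm), 10% Pd/C, EtOAc–MeOH, 25 °C, 3 h; Ar work-up
Reagents that add atoms: none
Why: Benzyl ether hydrogenolysis done at the ketone oxidation level, where there is no benzylic C-4 hydroxyl to be lost and neutral conditions leave C-2 and C-3 untouched.

Step 8
Reactants: 13 (2R,3R)-2-(3,4-dihydroxyphenyl)-3,7,8-trihydroxychroman-4-one; 12 melanoxetin (4 equiv, excess recovered)
Product: 16 5-[(2R,3S,4R)-2-(3,4-dihydroxyphenyl)-3,7,8-trihydroxy-3,4-dihydro-2H-chromen-4-yl]-2-(3,4-dihydroxyphenyl)-3,7,8-trihydroxy-4H-chromen-4-one (target), via (2R,3S,4R)-flavan-3,4-diol 14 (not isolated), via quinone methide 15 (not isolated)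
Conditions: NaBH4 (2 equiv), EtOH, 0 → 25 °C, Ar, 1 h; then added dropwise (6 h) to 12 in 1,4-dioxane–0.1 M aq. HCl, 40 °C, 24 h; Sephadex LH-20
Reagents that add atoms: none
Why: Proposed new method: NaBH4 reduces only the flavanone carbonyl (axial hydride, all-trans diol), and dilute acid ionises the diol to the 7-hydroxy-stabilised quinone methide, which melanoxetin captures by Friedel–Crafts attack anti to the adjacent 3-hydroxyl so that C-4 is set 3,4-trans (4R) under control of C-2 and C-3, the regiochemistry resting on C-5 being para to 8-OH, the only ring A oxygen not engaged in push-pull conjugation with the C-4 carbonyl; the closest known reaction is the acid-catalysed condensation of free phenolic flavan-3,4-diols with flavan-3-ols, here extended to a flavonol nucleophile.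

**Compound list**
1 | 1-(2,3,4-trihydroxyphenyl)ethan-1-one (gallacetophenone) | CC(=O)c1ccc(O)c(O)c1O | starting material
2 | 1-[3,4-bis(benzyloxy)-2-hydroxyphenyl]ethan-1-one | CC(=O)c1ccc(OCc2ccccc2)c(OCc2ccccc2)c1O | intermediate
3 | 3,4-bis(benzyloxy)benzaldehyde | O=Cc1ccc(OCc2ccccc2)c(OCc2ccccc2)c1 | starting material
4 | (E)-1-[3,4-bis(benzyloxy)-2-hydroxyphenyl]-3-[3,4-bis(benzyloxy)phenyl]prop-2-en-1-one | O=C(/C=C/c1ccc(OCc2ccccc2)c(OCc2ccccc2)c1)c1ccc(OCc2ccccc2)c(OCc2ccccc2)c1O | intermediate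
5 | racemic 7,8-bis(benzyloxy)-2-[3,4-bis(benzyloxy)phenyl]chroman-4-one, present in step 3 as its sodium enolate (racemate, C-2 not specified) | O=C1CC(c2ccc(OCc3ccccc3)c(OCc3ccccc3)c2)Oc2c1ccc(OCc1ccccc1)c2OCc1ccccc1 | intermediate
6 | racemic (2R*,3R*)-7,8-bis(benzyloxy)-2-[3,4-bis(benzyloxy)phenyl]-3-hydroxychroman-4-one (2,3-trans, both enantiomers) | O=C1c2ccc(OCc3ccccc3)c(OCc3ccccc3)c2O[C@H](c2ccc(OCc3ccccc3)c(OCc3ccccc3)c2)[C@H]1O.O=C1c2ccc(OCc3ccccc3)c(OCc3ccccc3)c2O[C@@H](c2ccc(OCc3ccccc3)c(OCc3ccccc3)c2)[C@@H]1O | intermediate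
7 | (2R,3R)-7,8-bis(benzyloxy)-2-[3,4-bis(benzyloxy)phenyl]-3-hydroxychroman-4-one | O=C1c2ccc(OCc3ccccc3)c(OCc3ccccc3)c2O[C@H](c2ccc(OCc3ccccc3)c(OCc3ccccc3)c2)[C@H]1O | intermediate
8 | (2S,3R,4S)-7,8-bis(benzyloxy)-2-[3,4-bis(benzyloxy)phenyl]chromane-3,4-diol | O[C@H]1c2ccc(OCc3ccccc3)c(OCc3ccccc3)c2O[C@@H](c2ccc(OCc3ccccc3)c(OCc3ccccc3)c2)[C@@H]1O | intermediate
9 | (2S,3S)-7,8-bis(benzyloxy)-2-[3,4-bis(benzyloxy)phenyl]-3-hydroxychroman-4-one | O=C1c2ccc(OCc3ccccc3)c(OCc3ccccc3)c2O[C@@H](c2ccc(OCc3ccccc3)c(OCc3ccccc3)c2)[C@@H]1O | intermediate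
10 | (2S)-7,8-bis(benzyloxy)-2-[3,4-bis(benzyloxy)phenyl]chromane-3,4-dione | O=C1C(=O)c2ccc(OCc3ccccc3)c(OCc3ccccc3)c2O[C@H]1c1ccc(OCc2ccccc2)c(OCc2ccccc2)c1 | intermediate
11 | 7,8-bis(benzyloxy)-2-[3,4-bis(benzyloxy)phenyl]-3-hydroxy-4H-chromen-4-one | O=c1c(O)c(-c2ccc(OCc3ccccc3)c(OCc3ccccc3)c2)oc2c(OCc3ccccc3)c(OCc3ccccc3)ccc12 | intermediate
12 | 2-(3,4-dihydroxyphenyl)-3,7,8-trihydroxy-4H-chromen-4-one (melanoxetin) | O=c1c(O)c(-c2ccc(O)c(O)c2)oc2c(O)c(O)ccc12 | intermediate
13 | (2R,3R)-2-(3,4-dihydroxyphenyl)-3,7,8-trihydroxychroman-4-one | O=C1c2ccc(O)c(O)c2O[C@H](c2ccc(O)c(O)c2)[C@H]1O | intermediate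
14 | (2R,3S,4R)-2-(3,4-dihydroxyphenyl)chromane-3,4,7,8-tetrol (2,3-trans-3,4-trans) | O[C@@H]1c2ccc(O)c(O)c2O[C@H](c2ccc(O)c(O)c2)[C@H]1O | intermediate
15 | (2R,3S)-2-(3,4-dihydroxyphenyl)-3,8-dihydroxy-2,3-dihydro-7H-chromen-7-one (ring A quinone methide) | O=C1C=CC2=C[C@H](O)[C@@H](c3ccc(O)c(O)c3)OC2=C1O | intermediate
16 | 5-[(2R,3S,4R)-2-(3,4-dihydroxyphenyl)-3,7,8-trihydroxy-3,4-dihydro-2H-chromen-4-yl]-2-(3,4-dihydroxyphenyl)-3,7,8-trihydroxy-4H-chromen-4-one | O=c1c(O)c(-c2ccc(O)c(O)c2)oc2c(O)c(O)cc([C@@H]3c4ccc(O)c(O)c4O[C@H](c4ccc(O)c(O)c4)[C@H]3O)c12 | target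

**Totals**
Total step count: 8. Longest linear sequence: 7 (steps 1–6, then 8).

**Three steps most likely to fail**

Step 8 (most likely). Melanoxetin is a weak nucleophile, attack at C-6 (ortho to 7-OH) is the expected competitor of C-5, and diol 14 can condense with itself. I judge C-6 attack to be a real possibility, so this step carries the main risk of the route. The fallback blocks C-6; it sets out from 2 and comes back at 16. NBS (MeCN, 0 °C) brominates 2 para to the free phenol and gives 1-[3,4-bis(benzyloxy)-5-bromo-2-hydroxyphenyl]ethan-1-one F1. Claisen–Schmidt condensation with 3 gives (E)-1-[3,4-bis(benzyloxy)-5-bromo-2-hydroxyphenyl]-3-[3,4-bis(benzyloxy)phenyl]prop-2-en-1-one F2. Algar–Flynn–Oyamada oxidation run to completion (H2O2, NaOH, 25 °C) gives 7,8-bis(benzyloxy)-2-[3,4-bis(benzyloxy)phenyl]-6-bromo-3-hydroxy-4H-chromen-4-one F3. BCl3 with pentamethylbenzene (CH2Cl2, −78 °C) removes the benzyl groups without touching bromine and gives 6-bromomelanoxetin F4. Condensation of F4 with diol 14 (made from 13 as in step 8) can then take place only at C-5 and gives the 6-bromo derivative of the target F5. H2 over Pd/C with Et3N removes the bromine and returns to 16. The blocked position is more hindered, so this may need longer reaction times.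

Step 4. The selectivity factor of the resolution is unknown for a 3-hydroxyflavanone. The fallback replaces resolution by asymmetric ring formation; it sets out from 4 and comes back at 7. MOMCl with iPr2NEt converts 4 into its 2'-O-methoxymethyl ether F6. Juliá–Colonna epoxidation (poly-L-leucine, urea–H2O2, DBU, THF) gives the (2R,3S)-epoxy ketone F7. HCl in MeOH (50 °C) removes the acetal, and the freed phenol opens the epoxide at the benzylic carbon with inversion (6-endo) to give 7 directly. Flavonol 11 is then made from 4 by Algar–Flynn–Oyamada oxidation run to completion, so steps 4 and 5 fall away.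

Step 3. Over-oxidation to the flavonol and aurone formation can erode the yield of 6. The fallback separates ring closure from hydroxylation; it sets out from 4 and comes back at 6. NaOAc in refluxing EtOH cyclises 4 to the racemic flavanone 5, which is isolated. TMSOTf with Et3N gives the silyl enol ether 7,8-bis(benzyloxy)-2-[3,4-bis(benzyloxy)phenyl]-4-(trimethylsilyloxy)-2H-chromene F8. Rubottom oxidation with dimethyldioxirane (acetone, −20 °C) anti to the 2-aryl group, followed by dilute acid, gives trans-6.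

**Further compounds**
F1 | step 8 | 1-[3,4-bis(benzyloxy)-5-bromo-2-hydroxyphenyl]ethan-1-one | CC(=O)c1cc(Br)c(OCc2ccccc2)c(OCc2ccccc2)c1O
F2 | step 8 | (E)-1-[3,4-bis(benzyloxy)-5-bromo-2-hydroxyphenyl]-3-[3,4-bis(benzyloxy)phenyl]prop-2-en-1-one | O=C(/C=C/c1ccc(OCc2ccccc2)c(OCc2ccccc2)c1)c1cc(Br)c(OCc2ccccc2)c(OCc2ccccc2)c1O
F3 | step 8 | 7,8-bis(benzyloxy)-2-[3,4-bis(benzyloxy)phenyl]-6-bromo-3-hydroxy-4H-chromen-4-one | O=c1c(O)c(-c2ccc(OCc3ccccc3)c(OCc3ccccc3)c2)oc2c(OCc3ccccc3)c(OCc3ccccc3)c(Br)cc12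
F4 | step 8 | 6-bromo-2-(3,4-dihydroxyphenyl)-3,7,8-trihydroxy-4H-chromen-4-one (6-bromomelanoxetin) | O=c1c(O)c(-c2ccc(O)c(O)c2)oc2c(O)c(O)c(Br)cc12
F5 | step 8 | 6-bromo-5-[(2R,3S,4S)-2-(3,4-dihydroxyphenyl)-3,7,8-trihydroxy-3,4-dihydro-2H-chromen-4-yl]-2-(3,4-dihydroxyphenyl)-3,7,8-trihydroxy-4H-chromen-4-one (same spatial arrangement as 16; the C-4 descriptor changes only because of bromine) | O=c1c(O)c(-c2ccc(O)c(O)c2)oc2c(O)c(O)c(Br)c([C@@H]3c4ccc(O)c(O)c4O[C@H](c4ccc(O)c(O)c4)[C@H]3O)c12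
F6 | step 4 | (E)-1-[3,4-bis(benzyloxy)-2-(methoxymethoxy)phenyl]-3-[3,4-bis(benzyloxy)phenyl]prop-2-en-1-one | O=C(/C=C/c1ccc(OCc2ccccc2)c(OCc2ccccc2)c1)c1ccc(OCc2ccccc2)c(OCc2ccccc2)c1OCOC
F7 | step 4 | [3,4-bis(benzyloxy)-2-(methoxymethoxy)phenyl][(2R,3S)-3-[3,4-bis(benzyloxy)phenyl]oxiran-2-yl]methanone | O=C([C@@H]1O[C@H]1c1ccc(OCc2ccccc2)c(OCc2ccccc2)c1)c1ccc(OCc2ccccc2)c(OCc2ccccc2)c1OCOC
F8 | step 3 | racemic 7,8-bis(benzyloxy)-2-[3,4-bis(benzyloxy)phenyl]-4-(trimethylsilyloxy)-2H-chromene | C[Si](C)(C)OC1=CC(c2ccc(OCc3ccccc3)c(OCc3ccccc3)c2)Oc2c1ccc(OCc1ccccc1)c2OCc1ccccc1
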